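**Plan**

1. Retrosynthesis: cut C12–C13 (Stille coupling to the butenolide), then trace the C9 side chain and the C8=C17 methylene back to a C9 ketone through a bromo enal, then cut ring A at C2–C3 and C4–C5. This leaves a ring B keto acid (from 2-methylcyclohexane-1,3-dione and methyl acrylate) and methyl buta-2,3-dienoate.
2. Forward: ring B is bought as the dione (C10 already carries C20). Ring A is annulated onto it in one operation and then dressed (C18 on C4, H on C5, OH on C3). Ring B is elaborated at C8/C9 and the butenolide is joined last.
3. Enabling feature: in ring A, C3 is the only oxygenated carbon and lies between unfunctionalized C2 and C4; C4 is α to the C19 carboxyl carbon; C5 is the ring A/ring B fusion carbon and can start as a ring B ketone. An allenoate (central carbon = C3, α-carbon = C4, ester = C19, CH2 terminus = masked C3 oxygen) therefore fits between a C2 radical and the C5 carbonyl.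
4. Stereochemistry: C10 from a CBS desymmetrization of the dione; C5 (trans fusion) and C4 (C18 trans, C19 cis to C20) from a Birch-type reductive methylation; C3 from axial hydride delivery; C9 from hydrogen delivery in an allylic diazene on the face away from C20; the E alkene from the (E)-distannane.

Key step: step 5

Remark: labdane numbering of the target is used for all intermediates (ring A = C1–C5 and C10; ring B = C5–C10; C17 = methylene carbon on C8; C18 = methyl on C4; C19 = oxygen-bearing carbon on C4; C20 = methyl on C10; side chain C11–C16).

Assumption: the sense of the CBS desymmetrization in step 2 is taken from the usual model (quaternary carbon as the large group, hydride anti to the longer chain), by analogy with the baker's yeast reduction of the 2-allyl analogue; if it were opposite, the (S)-catalyst would be used.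

**Route**

Step 1
Reactants: 1 2-methylcyclohexane-1,3-dione; 2 methyl acrylate
Product: 3 methyl 3-(1-methyl-2,6-dioxocyclohexyl)propanoate
Conditions: Et3N (1 equiv), 2 (3 equiv), MeCN, 70 °C
Reagents that add atoms: none
Why: Michael addition of the acidic 2-substituted 1,3-dione to the acrylate should give the C-alkylated, prochiral diketo ester and so places C1 and C2 on the future C10.

Step 2
Reactants: 3 diketo ester
Product: 4 methyl 3-[(1S,2S)-2-hydroxy-1-methyl-6-oxocyclohexyl]propanoate
Conditions: (R)-2-methyl-CBS-oxazaborolidine (0.2 equiv), catecholborane (1.1 equiv), toluene, −78 to −40 °C; MeOH quench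
Reagents that add atoms: none
Why: Corey–Bakshi–Shibata reduction used as an enantiotopic-group desymmetrization: the oxazaborolidine–borane complex should reduce one of the two equivalent ketones from one face (quaternary carbon as the large group, hydride anti to the longer chain), which sets the C9 carbinol as S and thereby fixes the quaternary C10 as S, while the ester is untouched.

Step 3
Reactants: 4 hydroxy keto ester
Product: 5 methyl 3-[(1S,2S)-2-(tert-butyldimethylsilyloxy)-1-methyl-6-oxocyclohexyl]propanoate
Conditions: TBSOTf (1.3 equiv), 2,6-lutidine (2 equiv), CH2Cl2, −78 to 0 °C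
Reagents that add atoms: tert-butyldimethylsilyl trifluoromethanesulfonate, CC(C)(C)[Si](C)(C)OS(=O)(=O)C(F)(F)F
Why: Silylation of the secondary alcohol (run on the crude alcohol to forestall δ-lactonization) blocks C9, so that C5 stays the only ketone and the later acid cannot lactonize.

Step 4
Reactants: 5 silyl ether ester
Product: 6 3-[(1S,2S)-2-(tert-butyldimethylsilyloxy)-1-methyl-6-oxocyclohexyl]propanoic acid
Conditions: LiOH·H2O (3 equiv), THF/H2O, 20 °C; then 1 M HCl to pH 3
Reagents that add atoms: lithium hydroxide monohydrate, [Li+].[OH-].O
Why: Saponification of the methyl ester should give the free acid needed as radical precursor; the hindered silyl ether and the non-epimerizable quaternary center are stable to LiOH.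

Step 5
Reactants: 6 silyl ether acid; 7 methyl buta-2,3-dienoate
Product: 11 ring A ketol (C3 methylidene; C4 methyl ester; C5 hydroxyl; mixture at C4 and C5), via primary C2 radical 8 (not isolated), via ester-substituted allyl radical 9 (not isolated), via cesium dienolate 10 (not isolated)
Conditions: Ir[dF(CF3)ppy]2(dtbbpy)PF6 (2 mol %), Cs2CO3 (1.0 equiv), 7 (3 equiv), degassed DMF (0.1 M), blue LEDs (450 nm), 20 °C
Reagents that add atoms: none
Why: Proposed new method: the photoexcited trivalent iridium complex oxidizes the cesium carboxylate of 6, loss of CO2 gives the primary radical 8 at C2 (polarity reversal of the former acrylate carbon), and 8 adds to the central carbon (C3) of allenoate 7 to give the allyl radical 9, which the reduced divalent iridium complex converts into dienolate 10. The α-carbon (C4) of 10 then adds to the only free ketone (C5) in a 6-(enolendo)-exo-trig aldol closure of ring A, the same mode as the aldol half of a Robinson annulation, and the methylidene left on C3 is a masked C3 ketone. The closest known reaction types are the decarboxylative photoredox Giese addition, in which the adduct radical is reduced to an enolate, and radical–polar crossover annulations in which that enolate is trapped by a tethered carbonyl group. The new stereocenters C4 and C5 need no control because both become sp2 in step 6, C10 is already fixed, and C9 is blocked as its silyl ether so that no second ketone competes. The step needs attack of 8 at the allene central carbon (the position that gives the ester-stabilized radical) and α- rather than γ-attack of the dienolate (the kinetic mode of ester dienolates toward carbonyl groups); an excess of 7 is used so that addition outruns 1,5-hydrogen transfer from C6.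

Step 6
Reactants: 11 ring A ketol
Product: 13 enone ester (C3 ketone; C4=C5; C4 methyl ester), via keto ketol 12 (not isolated)
Conditions: O3, CH2Cl2/MeOH, −78 °C; Me2S, −78 to 20 °C; then pyrrolidinium acetate (0.2 equiv), toluene, 60 °C
Reagents that add atoms: ozone, [O-][O+]=O
Why: Ozonolysis of the only alkene unmasks the C3 ketone with loss of the allene terminus as formaldehyde, and the resulting β-keto ester ketol should dehydrate by E1cB elimination (the dehydration half of a Robinson annulation) to the conjugated enone ester, which removes the uncontrolled centers at C4 and C5.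

Step 7
Reactants: 13 enone ester
Product: 15 trans-fused keto ester (C18 methyl trans to C20; C19 ester cis to C20; H5 trans to C20), via lithium enolate 14 (not isolated)
Conditions: Li (2.5 equiv), t-BuOH (1.0 equiv), NH3(l)/THF, −78 °C; isoprene; then MeI (5 equiv), −78 to −33 °C; NH4Cl
Reagents that add atoms: iodomethane, CI
Why: Birch-type reductive alkylation: electron transfer to the enone ester and protonation of C5 on the face opposite the angular C10 methyl should give the trans ring fusion, and the lithium β-keto ester enolate is then methylated on its less hindered face, trans to the axial C10 methyl, so that C18 is equatorial and the C19 ester axial and cis to C20.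

Step 8
Reactants: 15 trans-fused keto ester
Product: 16 C3 alcohol (equatorial hydroxyl cis to the C19 ester)
Conditions: NaBH4, MeOH, 0 °C
Reagents that add atoms: none
Why: Borohydride reduction of the C3 ketone by axial attack (the usual course for 4,4-disubstituted 3-keto decalins) should give the equatorial C3 alcohol, cis to the C19 ester, without touching the hindered ester.

Step 9
Reactants: 16 C3 alcohol
Product: 17 C3 acetate
Conditions: Ac2O, DMAP (cat.), pyridine, 20 °C
Reagents that add atoms: acetic anhydride, CC(=O)OC(C)=O
Why: Acetylation protects the C3 hydroxyl as an acid-stable ester for the oxidation, bromoformylation and Mitsunobu steps that follow.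

Step 10
Reactants: 17 C3 acetate
Product: 18 C9 alcohol
Conditions: 48% aq. HF, MeCN, 20 °C
Reagents that add atoms: none
Why: Fluoride-assisted cleavage of the Si–O bond frees the C9 hydroxyl, while the acetate and the methyl ester survive the acidic medium.

Step 11
Reactants: 18 C9 alcohol
Product: 19 C9 ketone
Conditions: Dess–Martin periodinane, CH2Cl2, 20 °C
Reagents that add atoms: none
Why: Dess–Martin oxidation of the secondary alcohol gives the C9 ketone, which can enolize only toward C8.

Step 12
Reactants: 19 C9 ketone
Product: 20 bromo enal (C8=C9; Br on C9; formyl carbon C17 on C8)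
Conditions: PBr3 (3 equiv), DMF (4 equiv), CHCl3, 0 to 60 °C; then aq. NaHCO3, 0 °C
Reagents that add atoms: N,N-dimethylformamide, CN(C)C=O; phosphorus tribromide, BrP(Br)Br; water, O
Why: Vilsmeier–Haack-type bromoformylation (Arnold reaction): the ketone enolizes only toward C8, so the bromoiminium reagent formylates C8 (bringing in C17 at the aldehyde level) and turns C9 into a vinyl bromide for coupling.

Step 13
Reactants: 20 bromo enal; 21 (E)-1,2-bis(tributylstannyl)ethene
Product: 22 dienyl stannane enal
Conditions: 21 (3 equiv), Pd2(dba)3 (2.5 mol %), AsPh3 (20 mol %), NMP, 50 °C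
Reagents that add atoms: none
Why: Stille coupling of the activated β-bromo enal with an excess of the (E)-distannane should transfer one stannylvinyl group with retention of geometry, joining C9 to C11 and leaving an (E)-alkenyl stannane at C12.

Step 14
Reactants: 22 dienyl stannane enal
Product: 23 primary allylic alcohol (C17 hydroxymethyl)
Conditions: NaBH4, CeCl3·7H2O, MeOH, −78 °C
Reagents that add atoms: none
Why: Luche reduction should give the primary allylic alcohol by 1,2-reduction of the dienal without touching the ester, the acetate or the stannane.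

Step 15
Reactants: 23 primary allylic alcohol
Product: 26 exocyclic methylene stannane (C8=C17; H9 trans to C20; C3 acetate; C19 methyl ester), via sulfonylhydrazine adduct 24 (not isolated), via allylic diazene 25 (not isolated)
Conditions: 2-nitrobenzenesulfonylhydrazide, PPh3, diethyl azodicarboxylate, N-methylmorpholine, −30 °C; then 20 °C
Reagents that add atoms: none
Why: Mitsunobu N-alkylation of the sulfonyl hydrazide by the only free hydroxyl, loss of the sulfinic acid and retro-ene loss of N2 from the allylic diazene (reductive 1,3-transposition) should move the double bond to C8=C17 and deliver hydrogen to C9 through a six-membered transition state on the face opposite the axial C10 methyl, which sets H9 trans to C20 with the side chain equatorial.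

Step 16
Reactants: 26 exocyclic methylene stannane
Product: 27 3,19-diol
Conditions: LiAlH4, THF, 0 to 50 °C; Fieser work-up
Reagents that add atoms: none
Why: LiAlH4 reduces the hindered axial C19 ester to the primary alcohol and cleaves the C3 acetate in the same operation, while the alkenyl stannane and the isolated alkenes are inert to hydride.

Step 17
Reactants: 27 3,19-diol
Product: 28 C19 acetate with free C3 hydroxyl
Conditions: AcCl (1.1 equiv), 2,4,6-collidine, CH2Cl2, −78 °C
Reagents that add atoms: acetyl chloride, CC(Cl)=O
Why: Kinetically selective acetylation of the primary C19 hydroxyl over the hindered secondary C3 hydroxyl at low temperature should install the acetate of the target.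

Step 18
Reactants: 28 C19 acetate stannane; 29 3-bromofuran-2(5H)-one
Product: 30 target (14-deoxy-11,12-didehydroandrographolide 19-acetate, CNP0346413.1)
Conditions: 29 (1.5 equiv), Pd2(dba)3 (5 mol %), AsPh3 (20 mol %), CuI (10 mol %), DMF, 20 to 45 °C
Reagents that add atoms: none
Why: Stille coupling of the (E)-alkenyl stannane with the α-bromo butenolide should form C12–C13 with retention of the E geometry under neutral conditions that tolerate the free alcohol, the acetate and the exocyclic methylene.

**Compound list**

1 | 2-methylcyclohexane-1,3-dione | CC1C(=O)CCCC1=O | starting material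
2 | methyl acrylate | C=CC(=O)OC | starting material
3 | methyl 3-(1-methyl-2,6-dioxocyclohexyl)propanoate | COC(=O)CCC1(C)C(=O)CCCC1=O | intermediate
4 | methyl 3-[(1S,2S)-2-hydroxy-1-methyl-6-oxocyclohexyl]propanoate | COC(=O)CC[C@@]1(C)[C@@H](O)CCCC1=O | intermediate
5 | methyl 3-[(1S,2S)-2-(tert-butyldimethylsilyloxy)-1-methyl-6-oxocyclohexyl]propanoate | COC(=O)CC[C@@]1(C)[C@@H](O[Si](C)(C)C(C)(C)C)CCCC1=O | intermediate
6 | 3-[(1S,2S)-2-(tert-butyldimethylsilyloxy)-1-methyl-6-oxocyclohexyl]propanoic acid | OC(=O)CC[C@@]1(C)[C@@H](O[Si](C)(C)C(C)(C)C)CCCC1=O | intermediate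
7 | methyl buta-2,3-dienoate | C=C=CC(=O)OC | starting material
8 | 2-[(1S,2S)-2-(tert-butyldimethylsilyloxy)-1-methyl-6-oxocyclohexyl]ethyl radical (radical at C2) | [CH2]C[C@@]1(C)[C@@H](O[Si](C)(C)C(C)(C)C)CCCC1=O | intermediate
9 | allyl radical from addition of 8 to the central carbon of 7 (radical at C4, α to the ester) | C=C(CC[C@@]1(C)[C@@H](O[Si](C)(C)C(C)(C)C)CCCC1=O)[CH]C(=O)OC | intermediate
10 | cesium dienolate of methyl 3-methylidene-5-[(1S,2S)-2-(tert-butyldimethylsilyloxy)-1-methyl-6-oxocyclohexyl]pentanoate | C=C(CC[C@@]1(C)[C@@H](O[Si](C)(C)C(C)(C)C)CCCC1=O)C=C([O-])OC.[Cs+] | intermediate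
11 | methyl 5-(tert-butyldimethylsilyloxy)-8a-hydroxy-4a-methyl-2-methylidenedecahydronaphthalene-1-carboxylate (labdane: C3 methylidene, C4 ester, C5 hydroxyl, C9 silyl ether; C9 and C10 as in 6; mixture at C4 and C5) | C=C1CC[C@@]2(C)[C@@H](O[Si](C)(C)C(C)(C)C)CCCC2(O)C1C(=O)OC | intermediate
12 | keto ketol: 2-oxo analogue of 11 (C3 ketone, C5 hydroxyl) | O=C1CC[C@@]2(C)[C@@H](O[Si](C)(C)C(C)(C)C)CCCC2(O)C1C(=O)OC | intermediate
13 | methyl 5-(tert-butyldimethylsilyloxy)-4a-methyl-2-oxo-2,3,4,4a,5,6,7,8-octahydronaphthalene-1-carboxylate (C3 ketone, C4=C5; C9 and C10 as in 6) | O=C1CC[C@@]2(C)[C@@H](O[Si](C)(C)C(C)(C)C)CCCC2=C1C(=O)OC | intermediate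
14 | lithium enolate (C3–O, C3=C4) of the trans-fused β-keto ester, H5 trans to C20 | C1CC[C@@H]2C(C(=O)OC)=C([O-])CC[C@@]2(C)[C@H]1O[Si](C)(C)C(C)(C)C.[Li+] | intermediate
15 | methyl 5-(tert-butyldimethylsilyloxy)-1,4a-dimethyl-2-oxodecahydronaphthalene-1-carboxylate, trans-fused, ester cis and C1 methyl trans to the angular methyl (labdane: 3-oxo, C19 ester, 9-silyl ether) | C1CC[C@@H]2[C@](C)(C(=O)OC)C(=O)CC[C@@]2(C)[C@H]1O[Si](C)(C)C(C)(C)C | intermediate
16 | C3 alcohol of 15, hydroxyl equatorial and cis to the C19 ester | C1CC[C@@H]2[C@](C)(C(=O)OC)[C@H](O)CC[C@@]2(C)[C@H]1O[Si](C)(C)C(C)(C)C | intermediate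
17 | C3 acetate of 16 | C1CC[C@@H]2[C@](C)(C(=O)OC)[C@H](OC(C)=O)CC[C@@]2(C)[C@H]1O[Si](C)(C)C(C)(C)C | intermediate
18 | 17 with free C9 hydroxyl | C1CC[C@@H]2[C@](C)(C(=O)OC)[C@H](OC(C)=O)CC[C@@]2(C)[C@H]1O | intermediate
19 | C9 ketone: methyl 2-acetoxy-1,4a-dimethyl-5-oxodecahydronaphthalene-1-carboxylate (ring A as in 17) | C1CC[C@@H]2[C@](C)(C(=O)OC)[C@H](OC(C)=O)CC[C@@]2(C)C1=O | intermediate
20 | bromo enal: C8=C9 alkene, Br on C9, formyl (C17) on C8, ring A as in 17 | O=CC=1CC[C@@H]2[C@](C)(C(=O)OC)[C@H](OC(C)=O)CC[C@@]2(C)C=1Br | intermediate
21 | (E)-1,2-bis(tributylstannyl)ethene | CCCC[Sn](CCCC)(CCCC)/C=C/[Sn](CCCC)(CCCC)CCCC | starting material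
22 | dienyl stannane enal: 20 with (E)-2-(tributylstannyl)ethenyl on C9 in place of Br | O=CC=1CC[C@@H]2[C@](C)(C(=O)OC)[C@H](OC(C)=O)CC[C@@]2(C)C=1/C=C/[Sn](CCCC)(CCCC)CCCC | intermediate
23 | primary allylic alcohol from 22 (C17 hydroxymethyl on C8) | OCC=1CC[C@@H]2[C@](C)(C(=O)OC)[C@H](OC(C)=O)CC[C@@]2(C)C=1/C=C/[Sn](CCCC)(CCCC)CCCC | intermediate
24 | N-(C17-allyl)-N-(2-nitrophenylsulfonyl)hydrazine from 23 | NN(CC=1CC[C@@H]2[C@](C)(C(=O)OC)[C@H](OC(C)=O)CC[C@@]2(C)C=1/C=C/[Sn](CCCC)(CCCC)CCCC)S(=O)(=O)c1ccccc1[N+](=O)[O-] | intermediate
25 | allylic diazene (HN=N on C17) | N=NCC=1CC[C@@H]2[C@](C)(C(=O)OC)[C@H](OC(C)=O)CC[C@@]2(C)C=1/C=C/[Sn](CCCC)(CCCC)CCCC | intermediate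
26 | C3 acetate, C19 methyl ester with C8=C17 exocyclic methylene, H9 trans to C20 and (E)-2-(tributylstannyl)ethenyl on C9 | C=C1CC[C@@H]2[C@](C)(C(=O)OC)[C@H](OC(C)=O)CC[C@@]2(C)[C@@H]1/C=C/[Sn](CCCC)(CCCC)CCCC | intermediate
27 | 3,19-diol of 26 | C=C1CC[C@@H]2[C@](C)(CO)[C@H](O)CC[C@@]2(C)[C@@H]1/C=C/[Sn](CCCC)(CCCC)CCCC | intermediate
28 | 19-acetate of 27 with free C3 hydroxyl | C=C1CC[C@@H]2[C@](C)(COC(C)=O)[C@H](O)CC[C@@]2(C)[C@@H]1/C=C/[Sn](CCCC)(CCCC)CCCC | intermediate
29 | 3-bromofuran-2(5H)-one | BrC1=CCOC1=O | starting material
30 | 14-deoxy-11,12-didehydroandrographolide 19-acetate (CNP0346413.1) | C=C1CC[C@@H]2[C@](C)(COC(C)=O)[C@H](O)CC[C@@]2(C)[C@@H]1/C=C/C1=CCOC1=O | target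

**Step count**

Total steps: 18. Longest linear sequence: 18 steps (1 to 30); 7, 21 and 29 are bought.

**Steps most likely to fail**

1. Step 5 (Proposed new method). What may go wrong: slow oxidation of the unactivated primary carboxylate; 1,5-hydrogen transfer from C6 to the C2 radical; base-induced isomerization or oligomerization of the allenoate; protonation or γ-attack of the dienolate before the α-aldol closure; addition of the product alkoxide to excess allenoate. Fallback (known chemistry): starting from acid 6, activation with 1,1'-carbonyldiimidazole and C-acylation of Mg(O2CCH2CO2Me)2 would give the β-keto ester F1, in which the carboxyl carbon of 6 is kept and becomes C3. Pyrrolidinium acetate in warm toluene would then close ring A by an intramolecular Knoevenagel-type aldol condensation, as in the second stage of a Robinson annulation, to give enone ester 13. The route is rejoined at 13 and step 6 is skipped.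

2. Step 15. What may go wrong: failure of the Mitsunobu N-alkylation at the hindered, ionization-prone dienylic carbinol (elimination or substitution without transposition), or loss of the stannyl group to the sulfinic acid that is released. Fallback: starting from allylic alcohol 23, formylation with acetic formic anhydride and pyridine would give the allylic formate F2. Pd(OAc)2 with PBu3 in THF (zerovalent palladium formed in the flask) would ionize it to a π-allylpalladium formate, which loses CO2 and delivers hydride to the more substituted terminus C9 from the palladium-bearing, less hindered face. This gives 26, where the route is rejoined.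

3. Step 2. What may go wrong: reduction of both ketones, poor discrimination between the two enantiotopic carbonyl groups (low enantiomeric purity at C10), or lactonization of the hydroxy ester. Fallback: starting from dione 1, C-allylation with allyl bromide in aqueous NaOH would give 2-allyl-2-methylcyclohexane-1,3-dione F3. Reduction with fermenting baker's yeast should give the (2S,3S)-hydroxy ketone F4, whose configuration corresponds to that of 4. Silylation as in step 3 would give the silyl ether F5, hydroboration–oxidation of the allyl group (9-BBN; then NaOH, H2O2) the primary alcohol F6, and oxidation with TEMPO and PhI(OAc)2 in MeCN/H2O the acid 6, where the route is rejoined.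

**Further compounds**

F1 | step 5 | methyl 3-oxo-5-[(1S,2S)-2-(tert-butyldimethylsilyloxy)-1-methyl-6-oxocyclohexyl]pentanoate | COC(=O)CC(=O)CC[C@@]1(C)[C@@H](O[Si](C)(C)C(C)(C)C)CCCC1=O
F2 | step 15 | formate ester of allylic alcohol 23 (formyloxy on C17) | O=COCC=1CC[C@@H]2[C@](C)(C(=O)OC)[C@H](OC(C)=O)CC[C@@]2(C)C=1/C=C/[Sn](CCCC)(CCCC)CCCC
F3 | step 2 | 2-allyl-2-methylcyclohexane-1,3-dione | C=CCC1(C)C(=O)CCCC1=O
F4 | step 2 | (2S,3S)-2-allyl-3-hydroxy-2-methylcyclohexan-1-one | C=CC[C@@]1(C)[C@@H](O)CCCC1=O
F5 | step 2 | (2S,3S)-2-allyl-3-(tert-butyldimethylsilyloxy)-2-methylcyclohexan-1-one | C=CC[C@@]1(C)[C@@H](O[Si](C)(C)C(C)(C)C)CCCC1=O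
F6 | step 2 | (2S,3S)-3-(tert-butyldimethylsilyloxy)-2-(3-hydroxypropyl)-2-methylcyclohexan-1-one | OCCC[C@@]1(C)[C@@H](O[Si](C)(C)C(C)(C)C)CCCC1=O
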